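**Strategy.** Everything rests on cutting the C8–C14 bond of ring C (friedelane numbering), the carbocycle that joins the aromatic AB half to the cis-fused DE half. An intramolecular reductive Heck reaction of a C8 enol triflate (ring B) onto a C14 exocyclic methylene (ring D) closes ring C as the last ring, builds the C14 quaternary centre beside quaternary C13 and turns the methylene carbon into the C26 angular methyl in one operation. Its precursor already holds every other ring: guaiane and benzodioxane (o-quinone hetero-Diels–Alder), ring B (aryne Diels–Alder), rings D and E (carvone Diels–Alder), joined at C9 by asymmetric phase-transfer alkylation. A final base-mediated alkene shift sets the C6=C7 bond and H8.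

Key step: step 26

Remark 1: triterpene atoms carry friedelane numbers (C1–C30, rings A–E); sesquiterpene atoms carry primed guaiane numbers (C1'–C15').
Remark 2: in the two catalyst-controlled steps (4 and 24) the named ligand or catalyst antipode is the one assumed to give the required configuration; both antipodes are available.

**Part A – guaiane diene (steps 1–8)**

Step 1
Reactants: 1 (S)-(+)-carvone
Product: 2 (S)-trimethyl{[2-methyl-5-(prop-1-en-2-yl)cyclohex-1-en-1-yl]oxy}silane
Conditions: LiBH(s-Bu)3, THF, −78 °C; then Me3SiCl, Et3N, −78 °C to rt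
Reagents that add atoms: chlorotrimethylsilane C[Si](C)(C)Cl
Why: Conjugate hydride reduction gives the enolate regiospecifically and O-silylation fixes it as the tetrasubstituted silyl enol ether; the carvone stereocentre (later C7') is untouched.

Step 2
Reactants: 2 silyl enol ether
Product: 3 (3S)-6-methyl-3-(prop-1-en-2-yl)-1-(trimethylsilyloxy)bicyclo[4.1.0]heptane (cis-fused cyclopropane; its two centres are not defined and are destroyed in step 3)
Conditions: Et2Zn, CH2I2, CH2Cl2, 0 °C
Reagents that add atoms: diiodomethane ICI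
Why: Simmons–Smith cyclopropanation (Furukawa variant) should take the electron-rich silyl enol ether far faster than the isopropenyl group.

Step 3
Reactants: 3 siloxycyclopropane
Product: 5 (S)-3-methyl-6-(prop-1-en-2-yl)cyclohept-2-en-1-one, via 3-chloro ketone 4 (not isolated)
Conditions: FeCl3, DMF, 0 °C to rt; then NaOAc, MeOH, reflux
Reagents that add atoms: none
Why: Saegusa–Ito ring expansion: one-electron oxidation opens the internal cyclopropane bond to the tertiary radical, and chlorine transfer then loss of HCl give the ring-enlarged enone with the new CH2 (C1') on the methyl-bearing side.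

Step 4
Reactants: 5 cycloheptenone
Product: 7 (2S,3R,6S)-2-(but-2-yn-1-yl)-3-methyl-6-(prop-1-en-2-yl)cycloheptan-1-one, via diphenylsilyl enol ether 6 (not isolated)
Conditions: CuCl (5 mol %), NaOt-Bu, (R)-p-tol-BINAP, Ph2SiH2, toluene, 0 °C; then Bu4N[Ph3SiF2], 1-bromobut-2-yne, CH2Cl2, rt
Reagents that add atoms: 1-bromobut-2-yne CC#CCBr
Why: Ligand-controlled copper hydride 1,4-reduction sets the C10' methyl centre (R) independently of remote C7' and leaves the enolate regiodefined at C1', which fluoride releases for C-alkylation trans to the new methyl (asymmetric conjugate reduction–alkylation); the C1' centre is erased in step 7.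

Step 5
Reactants: 7 alkynyl ketone
Product: 8 (2S,3R,6S)-3-methyl-2-(2-oxobutyl)-6-(prop-1-en-2-yl)cycloheptan-1-one
Conditions: Ph3PAuNTf2 (2 mol %), H2O, MeOH, rt
Reagents that add atoms: water O
Why: Gold-catalysed alkyne hydration, steered by 5-exo attack of the ring carbonyl oxygen on the activated alkyne, should put the new ketone on the alkyne carbon nearer the ring (1,4-diketone) and spare both alkenes.

Step 6
Reactants: 8 1,4-diketone
Product: 9 (5S,8R,8aS)-3,8-dimethyl-5-(prop-1-en-2-yl)-4,5,6,7,8,8a-hexahydroazulen-2(1H)-one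
Conditions: KOH, MeOH, reflux
Reagents that add atoms: none
Why: Intramolecular aldol condensation (ethyl-ketone α-carbon onto the ring carbonyl) closes the cyclopentenone with the tetrasubstituted C4'=C5' bond; C10' is not enolisable and keeps its configuration.

Step 7
Reactants: 9 bicyclic enone
Product: 10 (5S,8R)-3,8-dimethyl-5-(prop-1-en-2-yl)-1,4,5,6,7,8-hexahydroazulen-2-yl trifluoromethanesulfonate
Conditions: Tf2O, 2,6-di-tert-butyl-4-methylpyridine, CH2Cl2, 0 °C
Reagents that add atoms: triflic anhydride O=S(=O)(OS(=O)(=O)C(F)(F)F)C(F)(F)F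
Why: O-triflation with loss of the γ-proton at ring-fusion carbon C1' gives the linearly conjugated dienyl triflate (thermodynamic dienol triflate formation), which fixes the diene as C1'=C5' and C3'=C4'.

Step 8
Reactants: 10 dienyl triflate
Product: 11 (4R,7S)-1,4-dimethyl-7-(prop-1-en-2-yl)-3,4,5,6,7,8-hexahydroazulene (guaia-1(5),3,11-triene)
Conditions: Pd(OAc)2, PPh3, Bu3N, HCO2H, DMF, 40 °C; used at once
Reagents that add atoms: none
Why: Palladium-catalysed formate reduction of the alkenyl triflate replaces OTf by H without moving the double bonds, so the cyclopentadiene should form as one regioisomer and is used cold before 1,5-hydrogen shifts can scramble it.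

**Part B – silyloxydiene (step 9)**

Step 9
Reactants: 12 pent-1-en-3-one
Product: 13 (Z)-triisopropyl(penta-1,3-dien-3-yloxy)silane
Conditions: i-Pr3SiOTf, Et3N, CH2Cl2, 0 °C
Reagents that add atoms: triisopropylsilyl triflate CC(C)[Si](OS(=O)(=O)C(F)(F)F)(C(C)C)C(C)C
Why: Soft enolisation and O-silylation of the ethyl ketone should give the (Z)-2-silyloxydiene.

**Part C – benzodioxane and ring B (steps 10–13)**

Step 10
Reactants: 14 2-methylresorcinol
Product: 15 3-(tert-butyldimethylsilyloxy)-2-methylphenol
Conditions: t-BuMe2SiCl (1.0 equiv), imidazole, DMF, 0 °C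
Reagents that add atoms: tert-butyldimethylsilyl chloride CC(C)(C)[Si](C)(C)Cl
Why: Statistical monosilylation of the symmetric diol; the mono-ether is separated from diol and bis-ether.

Step 11
Reactants: 15 phenol, 11 guaiatriene
Product: 17 cis-fused benzodioxane (C3'–O–C2 and C4'–O–C3; arene carries 4-methyl and 5-OSiMe2t-Bu; dioxane oxygens on the face of the C10' methyl), via o-quinone 16 (not isolated)
Conditions: IBX, DMF, rt; then 11, CH2Cl2, −20 °C to rt
Reagents that add atoms: 2-iodoxybenzoic acid O=C1OI(=O)(O)c2ccccc12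
Why: ortho-Oxygenation gives the o-quinone, whose O=C–C=O unit adds suprafacially as heterodiene across the less hindered C3'=C4' bond (inverse-demand hetero-Diels–Alder, hence cis-fused dioxane); C3' should bond to O2 because the phenoxide then developing at O3 is not opposed by the para silyloxy donor, while facial selectivity towards the remote C7'/C10' centres is expected to be modest, so the isomer with both oxygens syn to the C10' methyl is separated by chromatography.

Step 12
Reactants: 17 aryl silyl ether
Product: 18 aryl triflate (C5–OTf)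
Conditions: CsF, PhNTf2, DMF, rt
Reagents that add atoms: N-phenylbis(trifluoromethanesulfonimide) O=S(=O)(N(c1ccccc1)S(=O)(=O)C(F)(F)F)C(F)(F)F
Why: Fluoride cleaves the aryl silyl ether and the phenoxide is triflated in the same flask, so no acid reaches the tertiary allylic aryl ether.

Step 13
Reactants: 18 aryl triflate, 13 silyloxydiene
Product: 21 1-methyl-2-tetralone fused to the benzodioxane (C8 ketone, C9–H epimers), via aryne 19 (not isolated), via silyl enol ether 20 (not isolated)
Conditions: lithium 2,2,6,6-tetramethylpiperidide (from 2,2,6,6-tetramethylpiperidine and n-BuLi), 13 (5 equiv), THF, −78 °C to rt; then Bu4NF, AcOH, THF, 0 °C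
Reagents that add atoms: none
Why: ortho-Lithiation at C10 (the only hydrogen beside the triflate) and loss of LiOTf give the C5–C10 aryne, which takes up the diene in a Diels–Alder reaction; the nucleophilic CHMe terminus bonds to C10, the aryne carbon remote from the C4 methyl (the two ring oxygens are placed symmetrically about the triple bond, so the flanking methyl decides), the CH2 terminus bonds to C5, and fluoride unmasks the ketone.

**Part D – DE fragment (steps 14–23)**

Step 14
Reactants: 22 (R)-(−)-carvone, 13 silyloxydiene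
Product: 23 cis-fused bicyclic enol ether (C22 ketone, C14–OSi(i-Pr)3 with C14=C15, 13α-methyl, 17β-methyl, 18β-H, 20β-isopropenyl)
Conditions: EtAlCl2, CH2Cl2, −78 to −20 °C
Reagents that add atoms: none
Why: Lewis-acid Diels–Alder reaction on the enone face anti to the isopropenyl group gives the cis ring junction (17β-methyl, 18β-H) in absolute form, with the nucleophilic CHMe terminus on β-carbon C18; the C13 centre (endo) is planarised again in step 16.

Step 15
Reactants: 23 Diels–Alder adduct
Product: 26 bicyclic ketone (C14 ketone, C22 now CH2), via N-silyl hydrazone 24 (not isolated), via deoxygenated silyl enol ether 25 (not isolated)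
Conditions: t-BuMe2SiNHNHSiMe2t-Bu, Sc(OTf)3 (1 mol %), CHCl3, rt to 55 °C; then KOt-Bu, t-BuOH, DMSO, 80 °C; then Bu4NF, AcOH, THF, 0 °C
Reagents that add atoms: none
Why: Only the free C22 ketone condenses (C14 is masked as the robust silyl enol ether), the N-silyl hydrazone collapses to CH2 with loss of N2 (Wolff–Kishner reduction, silyl hydrazone variant), and fluoride then releases the C14 ketone.

Step 16
Reactants: 26 ketone
Product: 27 chloroethyl ketone (C13: α-methyl, β-CH2CH2Cl)
Conditions: KH, THF, rt (equilibration); then ICH2CH2Cl, DMPU, 0 °C to rt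
Reagents that add atoms: 1-chloro-2-iodoethane ClCCI
Why: The thermodynamic, more substituted C13 enolate (favoured as in cis-fused 5β-3-keto steroids) is alkylated at the iodide terminus from the β face, because with the C20 isopropenyl equatorial the α face is covered by the axial C17–C22 bond.

Step 17
Reactants: 27 ketone
Product: 28 C14 dioxolane
Conditions: Me3SiOCH2CH2OSiMe3, Me3SiOTf (5 mol %), CH2Cl2, −78 to −20 °C
Reagents that add atoms: 1,2-bis(trimethylsilyloxy)ethane C[Si](C)(C)OCCO[Si](C)(C)C
Why: Silyl-triflate-catalysed ketalisation works on hindered ketones at low temperature and removes the only enolisable ketone before steps 18–20.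

Step 18
Reactants: 28 dioxolane
Product: 29 methyl ketone (C20 acetyl)
Conditions: O3, CH2Cl2/MeOH, −78 °C; then Me2S
Reagents that add atoms: ozone [O-][O+]=O
Why: Ozonolysis of the only alkene converts isopropenyl into acetyl.

Step 19
Reactants: 29 methyl ketone
Product: 31 methyl ester (C20–H, CO2Me), via carboxylic acid 30 (not isolated)
Conditions: Br2, NaOH, dioxane/H2O, 0 °C; then Me3SiCHN2, MeOH/toluene, rt
Reagents that add atoms: sodium hydroxide [Na+].[OH-]; (trimethylsilyl)diazomethane C[Si](C)(C)C=[N+]=[N-]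
Why: Haloform cleavage of the methyl ketone (no other enolisable carbonyl is present) and O-methylation of the acid; epimerisation at C20 is harmless because the centre is reset in step 20.

Step 20
Reactants: 31 ester
Product: 32 C20 quaternary ester (20β-methyl, 20α-CO2Me)
Conditions: LiN(i-Pr)2, THF, −78 °C; then MeI, DMPU, −78 to −20 °C
Reagents that add atoms: iodomethane CI
Why: Ester enolate methylation from the β face: in the conformer expected to dominate (the alternative puts a dioxolane oxygen syn-axial to C19 and the chloroethyl arm syn-axial to the C17 methyl) C13 is axial on ring E and shields the α face of C20, so MeI should enter equatorially.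

Step 21
Reactants: 32 dioxolane
Product: 33 C14 ketone
Conditions: 1 M aq. HCl, acetone, 40 °C
Reagents that add atoms: water O
Why: Acid hydrolysis of the ketal; the hindered ester and the primary chloride are stable.

Step 22
Reactants: 33 ketone
Product: 34 C14 exocyclic methylene
Conditions: Zn, CH2Br2, TiCl4, THF/CH2Cl2, 0 °C to rt
Reagents that add atoms: dibromomethane BrCBr
Why: Takai–Lombardo methylenation is non-basic, suits ketones beside quaternary carbon and leaves ester and alkyl chloride alone.

Step 23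
Reactants: 34 chloride
Product: 35 iodide (C11–I)
Conditions: NaI, butan-2-one, reflux
Reagents that add atoms: sodium iodide [Na+].[I-]
Why: Finkelstein exchange at the unhindered primary carbon.

**Part E – union, ring C and finish (steps 24–27)**

Step 24
Reactants: 21 tetralone, 35 iodide
Product: 36 C9-alkylated tetralone (9S; 9β-methyl in friedelane terms)
Conditions: 50% aq. NaOH, toluene, N-(4-trifluoromethylbenzyl)cinchoninium bromide (10 mol %), 15 °C, argon
Reagents that add atoms: none
Why: Asymmetric phase-transfer alkylation of a 1-methyl-2-tetralone at its benzylic α-carbon with a primary halide; the chiral ion pair, not the remote stereocentres, sets the C9 quaternary centre.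

Step 25
Reactants: 36 ketone
Product: 37 C8 enol triflate (C7=C8)
Conditions: KN(SiMe3)2, THF, −78 °C; then PhNTf2, −78 to 0 °C
Reagents that add atoms: N-phenylbis(trifluoromethanesulfonimide) O=S(=O)(N(c1ccccc1)S(=O)(=O)C(F)(F)F)C(F)(F)F
Why: The ketone can enolise only towards C7 (C9 is quaternary), so O-triflation gives a single alkenyl triflate.

Step 26
Reactants: 37 enol triflate
Product: 38 pentacyclic Δ7 compound (ring C closed; 13α-methyl, 14β-methyl)
Conditions: Pd(OAc)2 (10 mol %), PPh3, HCO2Na, Et4NCl, DMF, 80 °C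
Reagents that add atoms: none
Why: Zerovalent palladium inserts into the C8–OTf bond, the alkenylpalladium adds syn across the C14=CH2 bond with C8 going to C14, and the resulting neopentyl alkylpalladium at C26 has no β-hydrogen (C14 is now quaternary), so formate delivers hydride and C26 becomes the methyl group. The closest known reaction type is the intramolecular reductive Heck cyclisation that forms all-carbon quaternary centres. Ring C closes in the 6-exo-trig mode; the 7-endo alternative would need palladium on the fully substituted carbon. The new C14 centre is controlled by C13 through a chair-like ring C in which C12 and C8 are both equatorial on ring D, so the CH2Pd carbon ends axial and anti to the 13α-methyl (trans C/D junction, 14β-methyl). The step needs carbopalladation to outrun direct formate reduction of the alkenylpalladium and to prefer this alkene over the isopropenyl and tetrasubstituted alkenes; the four-atom tether between two quaternary carbons (C9, C13) holds the reacting ends together and the other alkenes are out of reach. C8 stays trigonal here, so its configuration is not committed until step 27.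

Step 27
Reactants: 38 Δ7 compound
Product: 39 target (C6=C7, 8α-H)
Conditions: KOt-Bu, DMSO, rt
Reagents that add atoms: none
Why: Base-mediated 1,4- to 1,2-dihydronaphthalene isomerisation: the doubly activated C6–H is removed, and the delocalised anion should be protonated at C8 from the α face, anti to the 9β- and 14β-methyl groups, to give the styrenic alkene, whose shielded tertiary C8–H is then slow to ionise again.

**Compound list**

1 | (S)-(+)-carvone | CC1=CC[C@@H](CC1=O)C(C)=C | starting material
2 | (S)-trimethyl{[2-methyl-5-(prop-1-en-2-yl)cyclohex-1-en-1-yl]oxy}silane | CC1=C(O[Si](C)(C)C)C[C@H](CC1)C(C)=C | intermediate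
3 | (3S)-6-methyl-3-(prop-1-en-2-yl)-1-(trimethylsilyloxy)bicyclo[4.1.0]heptane | C=C(C)[C@H]1CCC2(C)CC2(O[Si](C)(C)C)C1 | intermediate
4 | (6S)-3-chloro-3-methyl-6-(prop-1-en-2-yl)cycloheptan-1-one | C=C(C)[C@H]1CCC(C)(Cl)CC(=O)C1 | intermediate (not isolated)
5 | (S)-3-methyl-6-(prop-1-en-2-yl)cyclohept-2-en-1-one | CC1=CC(=O)C[C@H](CC1)C(C)=C | intermediate
6 | diphenylsilyl enol ether of (3R,6S)-3-methyl-6-(prop-1-en-2-yl)cycloheptanone | C=C(C)[C@H]1CC[C@@H](C)C=C(O[SiH](c2ccccc2)c2ccccc2)C1 | intermediate (not isolated)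
7 | (2S,3R,6S)-2-(but-2-yn-1-yl)-3-methyl-6-(prop-1-en-2-yl)cycloheptan-1-one | C=C(C)[C@H]1CC[C@@H](C)[C@H](CC#CC)C(=O)C1 | intermediate
8 | (2S,3R,6S)-3-methyl-2-(2-oxobutyl)-6-(prop-1-en-2-yl)cycloheptan-1-one | C=C(C)[C@H]1CC[C@@H](C)[C@H](CC(=O)CC)C(=O)C1 | intermediate
9 | (5S,8R,8aS)-3,8-dimethyl-5-(prop-1-en-2-yl)-4,5,6,7,8,8a-hexahydroazulen-2(1H)-one | C=C(C)[C@H]1CC[C@@H](C)[C@@H]2CC(=O)C(C)=C2C1 | intermediate
10 | (5S,8R)-3,8-dimethyl-5-(prop-1-en-2-yl)-1,4,5,6,7,8-hexahydroazulen-2-yl triflate | C=C(C)[C@H]1CC[C@@H](C)C2=C(C1)C(C)=C(OS(=O)(=O)C(F)(F)F)C2 | intermediate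
11 | (4R,7S)-1,4-dimethyl-7-(prop-1-en-2-yl)-3,4,5,6,7,8-hexahydroazulene | C=C(C)[C@H]1CC[C@@H](C)C2=C(C1)C(C)=CC2 | intermediate
12 | pent-1-en-3-one | C=CC(=O)CC | starting material
13 | (Z)-triisopropyl(penta-1,3-dien-3-yloxy)silane | C=C/C(O[Si](C(C)C)(C(C)C)C(C)C)=C/C | intermediate
14 | 2-methylresorcinol | Cc1c(O)cccc1O | starting material
15 | 3-(tert-butyldimethylsilyloxy)-2-methylphenol | Cc1c(O)cccc1O[Si](C)(C)C(C)(C)C | intermediate
16 | 4-(tert-butyldimethylsilyloxy)-3-methylcyclohexa-3,5-diene-1,2-dione | CC1=C(O[Si](C)(C)C(C)(C)C)C=CC(=O)C1=O | intermediate (not isolated)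
17 | cis-fused guaiane benzodioxane, arene 4-methyl-5-silyloxy | C=C(C)[C@H]1CC[C@@H](C)C2=C(C1)[C@]1(C)Oc3c(ccc(O[Si](C)(C)C(C)(C)C)c3C)O[C@@H]1C2 | intermediate
18 | guaiane benzodioxane C5 aryl triflate | C=C(C)[C@H]1CC[C@@H](C)C2=C(C1)[C@]1(C)Oc3c(ccc(OS(=O)(=O)C(F)(F)F)c3C)O[C@@H]1C2 | intermediate
19 | C5–C10 aryne of the benzodioxane | C=C(C)[C@H]1CC[C@@H](C)C2=C(C1)[C@]1(C)OC3=C(C)C#CC=C3O[C@@H]1C2 | intermediate (not isolated)
20 | triisopropylsilyl enol ether of the tetralone (C7=C8, C9–H epimers) | C=C(C)[C@H]1CC[C@@H](C)C2=C(C1)[C@]1(C)Oc3c(cc4c(c3C)CC=C(O[Si](C(C)C)(C(C)C)C(C)C)C4C)O[C@@H]1C2 | intermediate (not isolated)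
21 | benzodioxane-fused 1-methyl-2-tetralone (C8 ketone, C9–H epimers) | C=C(C)[C@H]1CC[C@@H](C)C2=C(C1)[C@]1(C)Oc3c(cc4c(c3C)CCC(=O)C4C)O[C@@H]1C2 | intermediate
22 | (R)-(−)-carvone | CC1=CC[C@H](CC1=O)C(C)=C | starting material
23 | cis-fused carvone Diels–Alder adduct (C22 ketone, C14 silyl enol ether) | C[C@@H]1[C@@H]2C[C@@H](C(C)=C)CC(=O)[C@]2(C)CC=C1O[Si](C(C)C)(C(C)C)C(C)C | intermediate
24 | C22 N-(tert-butyldimethylsilyl)hydrazone of 23 | C[C@@H]1[C@@H]2C[C@@H](C(C)=C)CC(=NN[Si](C)(C)C(C)(C)C)[C@]2(C)CC=C1O[Si](C(C)C)(C(C)C)C(C)C | intermediate (not isolated)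
25 | C22-deoxygenated silyl enol ether | C[C@@H]1[C@@H]2C[C@@H](C(C)=C)CC[C@]2(C)CC=C1O[Si](C(C)C)(C(C)C)C(C)C | intermediate (not isolated)
26 | cis-fused C14 ketone (13-methyl, 17β-methyl, 18β-H, 20β-isopropenyl) | C[C@@H]1[C@@H]2C[C@@H](C(C)=C)CC[C@]2(C)CCC1=O | intermediate
27 | 13β-(2-chloroethyl)-13α-methyl C14 ketone | ClCC[C@@]1(C)[C@@H]2C[C@@H](C(C)=C)CC[C@]2(C)CCC1=O | intermediate
28 | C14 ethylene ketal of 27 | ClCC[C@@]1(C)[C@@H]2C[C@@H](C(C)=C)CC[C@]2(C)CCC13OCCO3 | intermediate
29 | C20 acetyl ketal | ClCC[C@@]1(C)[C@@H]2C[C@@H](C(C)=O)CC[C@]2(C)CCC13OCCO3 | intermediate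
30 | C20 carboxylic acid ketal | ClCC[C@@]1(C)[C@@H]2C[C@@H](C(=O)O)CC[C@]2(C)CCC13OCCO3 | intermediate (not isolated)
31 | C20 methyl ester ketal | ClCC[C@@]1(C)[C@@H]2C[C@@H](C(=O)OC)CC[C@]2(C)CCC13OCCO3 | intermediate
32 | 20β-methyl-20α-methoxycarbonyl ketal | ClCC[C@@]1(C)[C@@H]2C[C@](C)(C(=O)OC)CC[C@]2(C)CCC13OCCO3 | intermediate
33 | DE chloro ketone (C14 ketone) | ClCC[C@@]1(C)[C@@H]2C[C@](C)(C(=O)OC)CC[C@]2(C)CCC1=O | intermediate
34 | DE chloride with C14 exocyclic methylene | ClCC[C@@]1(C)[C@@H]2C[C@](C)(C(=O)OC)CC[C@]2(C)CCC1=C | intermediate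
35 | DE iodide with C14 exocyclic methylene | ICC[C@@]1(C)[C@@H]2C[C@](C)(C(=O)OC)CC[C@]2(C)CCC1=C | intermediate
36 | (9S)-C9-alkylated tetralone (C8 ketone, seco ring C) | C=C(C)[C@H]1CC[C@@H](C)C2=C(C1)[C@]1(C)Oc3c(cc4c(c3C)CCC(=O)[C@@]4(C)CC[C@@]4(C)[C@@H]5C[C@](C)(C(=O)OC)CC[C@]5(C)CCC4=C)O[C@@H]1C2 | intermediate
37 | C8 enol triflate (C7=C8, seco ring C) | C=C(C)[C@H]1CC[C@@H](C)C2=C(C1)[C@]1(C)Oc3c(cc4c(c3C)CC=C(OS(=O)(=O)C(F)(F)F)[C@@]4(C)CC[C@@]4(C)[C@@H]5C[C@](C)(C(=O)OC)CC[C@]5(C)CCC4=C)O[C@@H]1C2 | intermediate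
38 | Δ7 pentacycle (ring C closed, C7=C8) | C=C(C)[C@H]1CC[C@@H](C)C2=C(C1)[C@]1(C)Oc3c(cc4c(c3C)CC=C3[C@@]4(C)CC[C@@]4(C)[C@@H]5C[C@](C)(C(=O)OC)CC[C@]5(C)CC[C@]34C)O[C@@H]1C2 | intermediate
39 | CNP0222748.1 | C=C(C)[C@H]1CC[C@@H](C)C2=C(C1)[C@]1(C)Oc3c(cc4c(c3C)C=C[C@H]3[C@@]4(C)CC[C@@]4(C)[C@@H]5C[C@](C)(C(=O)OC)CC[C@]5(C)CC[C@]34C)O[C@@H]1C2 | target

**Count and risks**

Total steps: 27. Longest linear sequence: 15 steps (1–8, 11–13, 24–27).

Most likely to fail:

1. Step 26. Carbopalladation at an alkene flanked by quaternary C13, from an alkenylpalladium flanked by quaternary C9, may be slower than formate reduction of the alkenylpalladium. Insertion on the other alkene face would give the cis C/D junction. The fallback closes the same bond by a radical chain instead of palladium. Ketone 36 is condensed with hydrazine (N2H4·H2O, Et3N, EtOH, 80 °C) to the hydrazone F4. Iodine and tetramethylguanidine in ether (Barton procedure) convert it into the alkenyl iodide F5. Bu3SnH at high concentration with AIBN in benzene at 80 °C generates the C8 alkenyl radical, which should cyclise 6-exo onto C14; the C26 radical is reduced to the methyl group, returning to 38.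

2. Step 11. The quinone may add to either face of the diene with little preference, and it may also react through its unsubstituted C=C bond as a carbocyclic dienophile. The fallback builds the dioxane stepwise under reagent control. Enone 9 is reduced with (R)-Me-CBS and BH3·SMe2 to the allylic alcohol F1. Quinone 16, made from 15 as in step 11, is reduced in the flask with Na2S2O4 to the catechol F2. Mitsunobu coupling (PPh3, DIAD, THF) at the less hindered O2–H with inversion at C3' gives the aryl ether F3. Aerobic oxidative cyclisation (Pd(OCOCF3)2, pyridine, Na2CO3, O2, toluene, 80 °C; syn oxypalladation by O3–H at C4', then β-hydride loss from C1') returns to 17.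

3. Step 27. The prototropic shift may stop at an equilibrium mixture of alkene isomers, or protonate C8 on the wrong face. The fallback replaces equilibration by a directed hydride delivery. Benzylic-allylic oxidation of 38 with DDQ in wet dioxane gives the 6-oxo-Δ7 enone F6. Luche reduction (NaBH4, CeCl3, MeOH) gives the 6β-alcohol F7, and formic acetic anhydride with pyridine gives the formate F8. Pd(OAc)2 and PBu3 in dioxane then deliver hydride from palladium to C8 anti to the leaving group with transposition of the alkene, returning to 39.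

Further compounds
F1 | step 11 | (2S,5S,8R,8aS)-3,8-dimethyl-5-(prop-1-en-2-yl)-1,2,4,5,6,7,8,8a-octahydroazulen-2-ol | C=C(C)[C@H]1CC[C@@H](C)[C@@H]2C[C@H](O)C(C)=C2C1
F2 | step 11 | 4-(tert-butyldimethylsilyloxy)-3-methylbenzene-1,2-diol | Cc1c(O[Si](C)(C)C(C)(C)C)ccc(O)c1O
F3 | step 11 | C3' aryl ether of the hexahydroazulene with free O3–H | C=C(C)[C@H]1CC[C@@H](C)[C@@H]2C[C@@H](Oc3ccc(O[Si](C)(C)C(C)(C)C)c(C)c3O)C(C)=C2C1
F4 | step 26 | C8 hydrazone of 36 | C=C(C)[C@H]1CC[C@@H](C)C2=C(C1)[C@]1(C)Oc3c(cc4c(c3C)CCC(=NN)[C@@]4(C)CC[C@@]4(C)[C@@H]5C[C@](C)(C(=O)OC)CC[C@]5(C)CCC4=C)O[C@@H]1C2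
F5 | step 26 | C8 alkenyl iodide (C7=C8) | C=C(C)[C@H]1CC[C@@H](C)C2=C(C1)[C@]1(C)Oc3c(cc4c(c3C)CC=C(I)[C@@]4(C)CC[C@@]4(C)[C@@H]5C[C@](C)(C(=O)OC)CC[C@]5(C)CCC4=C)O[C@@H]1C2
F6 | step 27 | 6-oxo-Δ7 enone | C=C(C)[C@H]1CC[C@@H](C)C2=C(C1)[C@]1(C)Oc3c(cc4c(c3C)C(=O)C=C3[C@@]4(C)CC[C@@]4(C)[C@@H]5C[C@](C)(C(=O)OC)CC[C@]5(C)CC[C@]34C)O[C@@H]1C2
F7 | step 27 | 6β-hydroxy-Δ7 compound | C=C(C)[C@H]1CC[C@@H](C)C2=C(C1)[C@]1(C)Oc3c(cc4c(c3C)[C@H](O)C=C3[C@@]4(C)CC[C@@]4(C)[C@@H]5C[C@](C)(C(=O)OC)CC[C@]5(C)CC[C@]34C)O[C@@H]1C2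
F8 | step 27 | 6β-formate of F7 | C=C(C)[C@H]1CC[C@@H](C)C2=C(C1)[C@]1(C)Oc3c(cc4c(c3C)[C@H](OC=O)C=C3[C@@]4(C)CC[C@@]4(C)[C@@H]5C[C@](C)(C(=O)OC)CC[C@]5(C)CC[C@]34C)O[C@@H]1C2
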